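Compound numbers are those of the steps and of the compound list that follows them.

## Analysis of the target

The target 28, (3S)-5,7-dimethoxy-3-{6-[(2S,5S,7S)-7-methyl-1,6-dioxaspiro[4.4]nonan-2-yl]hexyl}isobenzofuran-1(3H)-one, joins a 5,7-dimethoxyphthalide through an unbranched six-carbon chain to a dialkyl [4.4] spiroketal. Numbering used throughout: phthalide C1 (carbonyl), O2, C3, C3a, C4 to C7, C7a; chain C1' to C6' counted from C3; spiroketal O1'', C2'' (carries the chain), C3'', C4'', C5'' (spiro carbon), O6'', C7'' (carries the methyl), C8'', C9''; ring A is the arene, ring B the lactone, ring C the tetrahydrofuran of O1'' and ring D that of O6''. All four stereocentres are S. C3 is insulated from the others by the hexamethylene spacer, while C2'', C5'' and C7'' are related only through the spiro carbon: O6'' lies on the same face of ring C as the C2'' chain, and O1'' on the same face of ring D as the C7'' methyl. The sensitive functions are the ketal (acid ionizes it and epimerizes C5''), the benzylic lactone (opened by hydroxide, C3–O2 hydrogenolysable) and the electron-rich arene. The main difficulty is C5'': two five-membered rings give no chair and hence only a weak anomeric preference, so an acid-mediated closure should give both C5'' epimers and any later acid should scramble the centre again. C3 is the second difficulty, since nothing in the molecule can relay chirality to it and it has to be set by a reagent under non-acidic conditions. The plan rests on ring C: when C5'' is trigonal in a C4''=C5'' enol ether, an electrophile at C4'' and the C7'' oxygen at C5'' add anti, so that a removable substituent at C4'' fixes the spiro configuration kinetically.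

## Retrosynthetic reasoning

**28 to 26.** The C3–O2 bond of ring B is opened and C3 is taken back to the ketone level, giving keto ester 26. A remote benzylic carbinol is best made by enantioselective reduction of an aryl alkyl ketone, where the two flanking groups differ strongly. The forward reaction has to deliver hydride to one face only, without acid, and the hydroxy ester 27 must then close onto the neighbouring ester on its own.

**26 to 18 and 23.** The C3–C3a bond is cut between the arene and the chain. This divides the molecule into two halves of similar complexity, and the iodine of ester 23 fixes where the chain enters the arene, so the 5,7-dimethoxy pattern is unambiguous. Forward, arylmagnesium 24 must acylate on the N-methoxy-N-methylamide of 18 and stop at the ketone.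

**23 to 19.** The ester carbon is removed from 23 through acid 22 and aldehyde 21 to the commercial iodoarene 19. The directing effects of the two methoxy groups place the formyl group next to iodine, which is the position needed.

**18 to 17.** A C4''–I bond is added retrosynthetically. The iodide 17 is what a stereospecific anti addition to ring C delivers, and the halogen can later be removed by a neutral radical reduction that leaves C5'' untouched.

**17 to 15 (key disconnection).** The C5''–O6'' bond and the C4''–I bond are cut, which opens ring D and gives hydroxy enol ether 15. Cutting here turns the uncontrolled ketal centre into the outcome of an anti addition across C4''=C5''. Ring C rather than ring D carries the enol ether because its C2'' substituent is the larger one for facial bias, and because ring C comes directly from a lactone. The forward step must deliver iodine to the face opposite the C2'' chain and then close ring D trans to iodine.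

**15 to 10 and 12.** After masking the hydroxyl as silyl ether 14, the C5''–C9'' bond is cut at the sp2 carbon of the enol ether. This leads to ketene acetal phosphate 10 and alkylborane 13, which is made in the flask from alkene 12. The cut keeps the ring double bond in place, puts the C7'' stereocentre into the small chiral-pool alcohol 11, and needs only a basic sp2–sp3 coupling.

**10 to 5 and 6.** Phosphate 10 comes from lactone 9 by enolization at the more acidic lactone site. Lactone 9 is cut at C3''–C4'' and at the acyl C5''–O1'' bond to epoxide 5 and diethyl malonate 6, by way of the carboxylated lactone 8. Epoxide opening at the CH2 carbon does not touch C2''.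

**5 to 1.** Epoxide 5 is the slow-reacting enantiomer of racemate 4 in a hydrolytic kinetic resolution. Racemate 4 comes from alkene 3, the N-methoxy-N-methylamide of acid 1. The amide is installed first because it survives every later step and is the acyl donor for the aryl ketone.

## Alternatives that were turned down

**Alternative 1:** The spiro carbon is masked as a hydrazone and the C8''–C9'' and C3''–C4'' bonds on either side of it are cut. Forward, lithiated acetone N,N-dimethylhydrazone A2 opens (S)-propylene oxide A3, is lithiated again at its other methyl group and opens the long-chain epoxide tert-butyl{[(1S)-1-(3,5-dimethoxyphenyl)-7-[(2S)-oxiran-2-yl]heptyl]oxy}dimethylsilane A4. One flask gives (2S,8S,15S)-15-[(tert-butyldimethylsilyl)oxy]-15-(3,5-dimethoxyphenyl)-5-(2,2-dimethylhydrazinylidene)pentadecane-2,8-diol A1.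
- For it: it is the most convergent plan, both ring carbinols come from epoxides, and the carbon skeleton is reached in fewer steps than in the chosen route.
- Against it: unmasking the ketone and closing the ketal needs acid, so C5'' is set thermodynamically in a system with almost no bias. Epoxide A4 needs its own synthesis with two remote stereocentres. The C1 carbonyl must still be added to the arene after the acid-labile ketal exists.
- Comparison: it is stronger on convergence. The chosen route spends more steps but decides C5'' by a stereospecific addition and carries the C1 carbon in from the start.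

**Alternative 2:** Ring A is built late by cutting C3a–C7a and C6–C7. Forward, dimethyl malonate A6 adds to the β-carbon of (3E,5S)-5-[(tert-butyldimethylsilyl)oxy]-11-[(2S,5S,7S)-7-methyl-1,6-dioxaspiro[4.4]nonan-2-yl]undec-3-en-2-one A7, and the methyl-ketone enolate closes by Claisen condensation on a malonate ester. This gives methyl 2-{(S)-1-[(tert-butyldimethylsilyl)oxy]-7-[(2S,5S,7S)-7-methyl-1,6-dioxaspiro[4.4]nonan-2-yl]heptyl}-4,6-dioxocyclohexane-1-carboxylate A5, which is then dehydrogenated, O-methylated twice and lactonized.
- For it: the substitution pattern of ring A is fixed beyond doubt by the ring construction, and C3 is set in an aliphatic precursor.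
- Against it: the γ-silyloxy enone A7 can lose its γ-configuration or eliminate silanolate through the dienolate under the basic conditions. Aromatization of the dione ester needs halogen- or quinone-type oxidants that release acid in the presence of the ketal. The ring A pattern is available commercially in 19, so the steps buy nothing. The plan has no answer for C5''.
- Comparison: it equals or exceeds the chosen route only in regiochemical certainty of ring A, which the chosen route gets from the directing effects in step 12 at far lower cost.

**Alternative 3:** Ring B is formed from an alkyne by cutting C3a–C3 and C3–O2. Forward, 2-iodo-4,6-dimethoxybenzoic acid A10 (the same compound as 22) couples with (2S,5S,7S)-2-(hept-6-yn-1-yl)-7-methyl-1,6-dioxaspiro[4.4]nonane A9 under zerovalent palladium and CuI. The carboxylate then adds 5-exo-dig to give (Z)-5,7-dimethoxy-3-{6-[(2S,5S,7S)-7-methyl-1,6-dioxaspiro[4.4]nonan-2-yl]hexylidene}isobenzofuran-1(3H)-one A8, and C3 is set by enantioselective hydrogenation.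
- For it: ring B and the whole skeleton form in one step, no ester-bearing organomagnesium is needed, and the end-game is one step shorter than in the chosen route.
- Against it: with an alkyl-substituted alkyne, 6-endo closure to the isocoumarin competes. Enantioselective hydrogenation of an enol lactone whose only substituent is an alkyl chain is much less general than ketone reduction, and the benzylic C3–O2 bond can be hydrogenolysed. The plan has no answer for C5''.
- Comparison: it is stronger on end-game length. The chosen route sets C3 by a ketone reduction with well-understood facial preference and addresses C5'' directly.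

Key step: step 10

Remark on the chemistry: the (S,S) enantiomer of the cobalt salen catalyst is taken to consume the (R)-epoxide of a monoalkyl oxirane and leave the (S)-epoxide; commercial (S)-but-3-en-2-ol is taken as enantiopure.

## Route

Step 1
Reactants: 1 non-8-enoic acid
Product: 3 N-methoxy-N-methylnon-8-enamide, via acyl imidazolide 2 (not isolated)
Conditions: CDI, CH2Cl2, rt; then MeNHOMe·HCl, rt
Reagents that add atoms: 1,1'-carbonyldiimidazole, O=C(n1ccnc1)n1ccnc1 (its imidazolyl group is held in 2 only); N,O-dimethylhydroxylamine hydrochloride, CNOC.Cl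
Why: Acyl imidazolide formation followed by aminolysis is a standard amide coupling that leaves the terminal alkene alone; the amide made here later serves as the acyl donor for the aryl ketone.

Step 2
Reactants: 3 N-methoxy-N-methylnon-8-enamide
Product: 4 racemic N-methoxy-N-methyl-7-(oxiran-2-yl)heptanamide
Conditions: mCPBA, NaHCO3, CH2Cl2, 0 °C → rt
Reagents that add atoms: 3-chloroperoxybenzoic acid, OOC(=O)c1cccc(Cl)c1
Why: Prilezhaev epoxidation of the monosubstituted alkene; the amide is inert to the peracid, and the racemate is accepted because the next step resolves it.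

Step 3
Reactants: 4 racemic N-methoxy-N-methyl-7-(oxiran-2-yl)heptanamide
Product: 5 N-methoxy-N-methyl-7-[(2S)-oxiran-2-yl]heptanamide
Conditions: (S,S)-(salen)Co(OAc) (0.5 mol %; salen = N,N'-bis(3,5-di-tert-butylsalicylidene)cyclohexane-1,2-diamine dianion; trivalent cobalt), H2O (0.55 equiv), THF, 0 °C → rt
Reagents that add atoms: none
Why: Hydrolytic kinetic resolution of a terminal epoxide: the (S,S) complex is expected to hydrate the (R)-epoxide selectively by cooperative bimetallic activation and leave (S)-5, which fixes C2''. The polar diol is removed by chromatography.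

Step 4
Reactants: 5 N-methoxy-N-methyl-7-[(2S)-oxiran-2-yl]heptanamide; 6 diethyl malonate
Product: 8 ethyl (5S)-5-{7-[methoxy(methyl)amino]-7-oxoheptyl}-2-oxotetrahydrofuran-3-carboxylate (both C3 epimers), via hydroxy malonate 7 (not isolated)
Conditions: NaOEt, EtOH, rt → 50 °C; AcOH quench
Reagents that add atoms: none
Why: The soft malonate anion opens the epoxide at the unhindered CH2 by SN2 attack, so C2'' is not touched, and the alkoxide then lactonizes onto one ester (5-exo-trig). The amide survives because free ethoxide is kept low by the more acidic malonate and product.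

Step 5
Reactants: 8 ethyl (5S)-5-{7-[methoxy(methyl)amino]-7-oxoheptyl}-2-oxotetrahydrofuran-3-carboxylate
Product: 9 N-methoxy-N-methyl-7-[(2S)-5-oxotetrahydrofuran-2-yl]heptanamide
Conditions: LiCl, H2O, DMSO, 140 °C
Reagents that add atoms: none
Why: Krapcho dealkoxycarbonylation: chloride dealkylates the activated ester, the carboxylate loses CO2 and water protonates the enolate. The medium is neutral, so the lactone, the amide and C2'' are preserved.

Step 6
Reactants: 9 N-methoxy-N-methyl-7-[(2S)-5-oxotetrahydrofuran-2-yl]heptanamide
Product: 10 (S)-5-{7-[methoxy(methyl)amino]-7-oxoheptyl}-4,5-dihydrofuran-2-yl diphenyl phosphate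
Conditions: KN(SiMe3)2, (PhO)2P(O)Cl, DMPU, THF, −78 °C
Reagents that add atoms: diphenyl chlorophosphate, O=P(Cl)(Oc1ccccc1)Oc1ccccc1
Why: The lactone α-hydrogens are several pKa units more acidic than those next to the amide, which KN(SiMe3)2 cannot enolize to a useful extent, so deprotonation and in situ O-phosphorylation should occur only at the lactone (ketene acetal phosphate formation). The crude phosphate is passed through Et3N-treated silica and used at once.

Step 7
Reactants: 11 (S)-but-3-en-2-ol
Product: 12 (S)-tert-butyl(but-3-en-2-yloxy)dimethylsilane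
Conditions: TBSCl, imidazole, CH2Cl2, 0 °C → rt
Reagents that add atoms: tert-butyldimethylsilyl chloride, CC(C)(C)[Si](C)(C)Cl
Why: Standard silylation of a secondary allylic alcohol; no bond to the stereocentre is involved, so the (S) configuration that becomes C7'' is retained.

Step 8
Reactants: 12 (S)-tert-butyl(but-3-en-2-yloxy)dimethylsilane; 10 (S)-5-{7-[methoxy(methyl)amino]-7-oxoheptyl}-4,5-dihydrofuran-2-yl diphenyl phosphate
Product: 14 7-{(S)-5-[(S)-3-(tert-butyldimethylsilyloxy)butyl]-2,3-dihydrofuran-2-yl}-N-methoxy-N-methylheptanamide, via B-alkyl-9-BBN 13 (not isolated)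
Conditions: 12, 9-BBN, THF, 0 °C → rt; then aq Cs2CO3, 10, PdCl2(dppf) (5 mol %), DMF, rt → 50 °C
Reagents that add atoms: 9-borabicyclo[3.3.1]nonane, B1C2CCCC1CCC2 (its boron is held in 13 only)
Why: Anti-Markovnikov hydroboration puts boron on the terminal carbon (the future C9''), and the B-alkyl Suzuki–Miyaura coupling replaces the phosphate of the ketene acetal by this sp3 carbon with the ring double bond left in place. Neither stereocentre takes part, and the basic medium protects the acid-labile enol ether.

Step 9
Reactants: 14 7-{(S)-5-[(S)-3-(tert-butyldimethylsilyloxy)butyl]-2,3-dihydrofuran-2-yl}-N-methoxy-N-methylheptanamide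
Product: 15 7-{(S)-5-[(S)-3-hydroxybutyl]-2,3-dihydrofuran-2-yl}-N-methoxy-N-methylheptanamide
Conditions: Bu4NF, THF, 0 °C → rt; aq NaHCO3 work-up, Et3N-treated silica
Reagents that add atoms: none
Why: Fluoride cleaves the secondary silyl ether under basic conditions in which the enol ether and the amide are stable. The hydroxy enol ether is kept away from acid and carried straight into step 10 so that it cannot close by proton catalysis.

Step 10
Reactants: 15 7-{(S)-5-[(S)-3-hydroxybutyl]-2,3-dihydrofuran-2-yl}-N-methoxy-N-methylheptanamide
Product: 17 7-[(2S,4S,5S,7S)-4-iodo-7-methyl-1,6-dioxaspiro[4.4]nonan-2-yl]-N-methoxy-N-methylheptanamide, via iodo-oxocarbenium ion 16 (not isolated)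
Conditions: NIS, NaHCO3, CH2Cl2–THF, −78 → −40 °C, dark; aq Na2S2O3/NaHCO3
Reagents that add atoms: N-iodosuccinimide, O=C1CCC(=O)N1I
Why: N-Iodosuccinimide transfers an iodonium equivalent to the electron-rich C4'' of the ring C enol ether, giving the β-iodo oxocarbenium ion 16, and the C7'' hydroxyl then adds to C5''. The closest known reaction type is the trans halo-etherification of cyclic enol ethers, as in iodo-glycosylation and iodo-spiroketalization of glycals. Ring D closes by 5-exo-trig attack on the C5''=O1'' bond of the cation, forming the C5''–O6'' bond. C4'' is set by substrate control: iodine is expected on the face of ring C opposite the C2'' chain, a 1,3 steric bias across a nearly flat ring that is likely to be modest. C5'' is set relative to C4'' by the anti addition, since the hydroxyl enters trans to the large C–I bond for steric and stereoelectronic reasons, which puts O6'' cis to the C2'' chain as in 28. The step therefore needs facial selectivity in iodine delivery, which the C2'' substituent provides, and strict anti addition, which the iodine itself provides. NaHCO3 and low temperature suppress proton-catalysed closure, and the electron-withdrawing iodine slows re-ionization of the new ketal, so the kinetic configuration is kept and the trans adduct from the other face can be removed on Et3N-treated silica. The amide is inert to the reagent.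

Step 11
Reactants: 17 7-[(2S,4S,5S,7S)-4-iodo-7-methyl-1,6-dioxaspiro[4.4]nonan-2-yl]-N-methoxy-N-methylheptanamide
Product: 18 N-methoxy-N-methyl-7-[(2S,5S,7S)-7-methyl-1,6-dioxaspiro[4.4]nonan-2-yl]heptanamide
Conditions: Bu3SnH, AIBN (cat.), toluene, 80 °C; KF work-up
Reagents that add atoms: none
Why: Radical chain dehalogenation: the stannyl radical abstracts iodine and the C4'' radical takes hydrogen from Bu3SnH. The medium is neutral and no oxocarbenium ion forms, so C5'' keeps its configuration, and a β-alkoxy radical does not fragment by C–O scission.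

Step 12
Reactants: 19 1-iodo-3,5-dimethoxybenzene
Product: 21 2-iodo-4,6-dimethoxybenzaldehyde, via iminium chloride 20 (not isolated)
Conditions: POCl3, DMF, 0 → 70 °C; then H2O, NaOAc
Reagents that add atoms: N,N-dimethylformamide, CN(C)C=O; phosphoryl chloride, O=P(Cl)(Cl)Cl (its chloride is held in 20 only); water, O
Why: Vilsmeier–Haack formylation: the chloroiminium electrophile attacks the position para to one methoxy group and ortho to the other (next to iodine) in preference to the more crowded position between the two methoxy groups. Hydrolysis of iminium salt 20 releases the aldehyde.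

Step 13
Reactants: 21 2-iodo-4,6-dimethoxybenzaldehyde
Product: 22 2-iodo-4,6-dimethoxybenzoic acid
Conditions: NaClO2, NaH2PO4, 2-methyl-2-butene, t-BuOH–H2O, rt
Reagents that add atoms: sodium chlorite, [Na+].[O-]Cl=O
Why: Pinnick oxidation converts the hindered aldehyde to the acid under mild conditions; 2-methyl-2-butene traps HOCl so that the electron-rich ring is not chlorinated.

Step 14
Reactants: 22 2-iodo-4,6-dimethoxybenzoic acid
Product: 23 methyl 2-iodo-4,6-dimethoxybenzoate
Conditions: MeI, K2CO3, DMF, rt
Reagents that add atoms: iodomethane, CI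
Why: SN2 O-alkylation of the carboxylate is insensitive to the two ortho substituents that would slow an acid-catalysed esterification.

Step 15
Reactants: 23 methyl 2-iodo-4,6-dimethoxybenzoate; 18 N-methoxy-N-methyl-7-[(2S,5S,7S)-7-methyl-1,6-dioxaspiro[4.4]nonan-2-yl]heptanamide
Product: 26 methyl 2-{7-[(2S,5S,7S)-7-methyl-1,6-dioxaspiro[4.4]nonan-2-yl]heptanoyl}-4,6-dimethoxybenzoate, via arylmagnesium chloride 24 (not isolated), via magnesium hemiaminal chelate 25 (not isolated)
Conditions: 23, i-PrMgCl·LiCl, THF, −40 °C; then 18, −40 → 0 °C; pH 7 phosphate buffer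
Reagents that add atoms: isopropylmagnesium chloride–lithium chloride, CC(C)[Mg]Cl.[Li+].[Cl-] (its MgCl is held in 24 and 25 only)
Why: Iodine–magnesium exchange is fast at the iodide flanked by the chelating ester and gives arylmagnesium 24, whose own ester is shielded by two ortho substituents. It adds to the N-methoxy-N-methylamide to give chelate 25, which does not collapse until the neutral quench, so the ketone forms without over-addition (Grignard acylation of an N-methoxy-N-methylamide). The spiroketal sees only basic and neutral conditions.

Step 16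
Reactants: 26 methyl 2-{7-[(2S,5S,7S)-7-methyl-1,6-dioxaspiro[4.4]nonan-2-yl]heptanoyl}-4,6-dimethoxybenzoate
Product: 28 (3S)-5,7-dimethoxy-3-{6-[(2S,5S,7S)-7-methyl-1,6-dioxaspiro[4.4]nonan-2-yl]hexyl}isobenzofuran-1(3H)-one, via hydroxy ester 27 (not isolated)
Conditions: RuCl(p-cymene)[(S,S)-TsDPEN] (2 mol %), HCO2H/Et3N (1:2 mol/mol), DMF, 40 °C
Reagents that add atoms: none
Why: Asymmetric transfer hydrogenation by the bifunctional ruthenium hydride/NH catalyst: the face of the aryl alkyl ketone is chosen by the CH/π contact between the p-cymene ligand and the aryl ring, and the (S,S) ligand should give the (S) carbinol by analogy with simple aryl alkyl ketones (reagent control, no influence from the remote ketal). Hydroxy ester 27 then closes onto the neighbouring ester (5-exo-trig) with loss of methanol to form ring B. Triethylamine in excess keeps the medium from turning acidic, so C5'' is not epimerized.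

## Compound list

1 | non-8-enoic acid | C=CCCCCCCC(=O)O | starting material
2 | 1-(1H-imidazol-1-yl)non-8-en-1-one | C=CCCCCCCC(=O)n1ccnc1 | intermediate (not isolated)
3 | N-methoxy-N-methylnon-8-enamide | C=CCCCCCCC(=O)N(C)OC | intermediate
4 | racemic N-methoxy-N-methyl-7-(oxiran-2-yl)heptanamide | CON(C)C(=O)CCCCCCC1CO1 | intermediate
5 | N-methoxy-N-methyl-7-[(2S)-oxiran-2-yl]heptanamide | CON(C)C(=O)CCCCCC[C@H]1CO1 | intermediate
6 | diethyl malonate | CCOC(=O)CC(=O)OCC | starting material
7 | diethyl 2-{(2S)-2-hydroxy-9-[methoxy(methyl)amino]-9-oxononyl}propanedioate | CON(C)C(=O)CCCCCC[C@H](O)CC(C(=O)OCC)C(=O)OCC | intermediate (not isolated)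
8 | ethyl (5S)-5-{7-[methoxy(methyl)amino]-7-oxoheptyl}-2-oxotetrahydrofuran-3-carboxylate (both C3 epimers) | CON(C)C(=O)CCCCCC[C@H]1CC(C(=O)OCC)C(=O)O1 | intermediate
9 | N-methoxy-N-methyl-7-[(2S)-5-oxotetrahydrofuran-2-yl]heptanamide | CON(C)C(=O)CCCCCC[C@H]1CCC(=O)O1 | intermediate
10 | (S)-5-{7-[methoxy(methyl)amino]-7-oxoheptyl}-4,5-dihydrofuran-2-yl diphenyl phosphate | CON(C)C(=O)CCCCCC[C@H]1CC=C(OP(=O)(Oc2ccccc2)Oc2ccccc2)O1 | intermediate
11 | (S)-but-3-en-2-ol | C=C[C@H](C)O | starting material
12 | (S)-tert-butyl(but-3-en-2-yloxy)dimethylsilane | C=C[C@H](C)O[Si](C)(C)C(C)(C)C | intermediate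
13 | 9-[(3S)-3-(tert-butyldimethylsilyloxy)butyl]-9-borabicyclo[3.3.1]nonane | B1(CC[C@H](C)O[Si](C)(C)C(C)(C)C)C2CCCC1CCC2 | intermediate (not isolated)
14 | 7-{(S)-5-[(S)-3-(tert-butyldimethylsilyloxy)butyl]-2,3-dihydrofuran-2-yl}-N-methoxy-N-methylheptanamide | CON(C)C(=O)CCCCCC[C@H]1CC=C(CC[C@H](C)O[Si](C)(C)C(C)(C)C)O1 | intermediate
15 | 7-{(S)-5-[(S)-3-hydroxybutyl]-2,3-dihydrofuran-2-yl}-N-methoxy-N-methylheptanamide | CON(C)C(=O)CCCCCC[C@H]1CC=C(CC[C@H](C)O)O1 | intermediate
16 | β-iodo oxocarbenium ion of ring C (iodine at C4'' trans to the C2'' chain, C7'' hydroxyl free) | CON(C)C(=O)CCCCCC[C@H]1C[C@H](I)C(CC[C@H](C)O)=[O+]1 | intermediate (not isolated)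
17 | 7-[(2S,4S,5S,7S)-4-iodo-7-methyl-1,6-dioxaspiro[4.4]nonan-2-yl]-N-methoxy-N-methylheptanamide | CON(C)C(=O)CCCCCC[C@H]1C[C@H](I)[C@]3(CC[C@H](C)O3)O1 | intermediate
18 | N-methoxy-N-methyl-7-[(2S,5S,7S)-7-methyl-1,6-dioxaspiro[4.4]nonan-2-yl]heptanamide | CON(C)C(=O)CCCCCC[C@H]1CC[C@]3(CC[C@H](C)O3)O1 | intermediate
19 | 1-iodo-3,5-dimethoxybenzene | COc1cc(I)cc(OC)c1 | starting material
20 | N-[(2-iodo-4,6-dimethoxyphenyl)methylidene]-N-methylmethanaminium chloride | C[N+](C)=Cc1c(I)cc(OC)cc1OC.[Cl-] | intermediate (not isolated)
21 | 2-iodo-4,6-dimethoxybenzaldehyde | O=Cc1c(I)cc(OC)cc1OC | intermediate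
22 | 2-iodo-4,6-dimethoxybenzoic acid | OC(=O)c1c(I)cc(OC)cc1OC | intermediate
23 | methyl 2-iodo-4,6-dimethoxybenzoate | COC(=O)c1c(I)cc(OC)cc1OC | intermediate
24 | [3,5-dimethoxy-2-(methoxycarbonyl)phenyl]magnesium chloride (LiCl complex) | COC(=O)c1c([Mg]Cl)cc(OC)cc1OC | intermediate (not isolated)
25 | chloromagnesium alkoxide of the aryl N-methoxy-N-methyl hemiaminal (adduct of 24 and 18, carbinol centre undefined) | COC(=O)c1c(OC)cc(OC)cc1C(O[Mg]Cl)(N(C)OC)CCCCCC[C@H]2CC[C@]3(CC[C@H](C)O3)O2 | intermediate (not isolated)
26 | methyl 2-{7-[(2S,5S,7S)-7-methyl-1,6-dioxaspiro[4.4]nonan-2-yl]heptanoyl}-4,6-dimethoxybenzoate | COC(=O)c1c(OC)cc(OC)cc1C(=O)CCCCCC[C@H]2CC[C@]3(CC[C@H](C)O3)O2 | intermediate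
27 | methyl 2-{(1S)-1-hydroxy-7-[(2S,5S,7S)-7-methyl-1,6-dioxaspiro[4.4]nonan-2-yl]heptyl}-4,6-dimethoxybenzoate | COC(=O)c1c(OC)cc(OC)cc1[C@@H](O)CCCCCC[C@H]2CC[C@]3(CC[C@H](C)O3)O2 | intermediate (not isolated)
28 | (3S)-5,7-dimethoxy-3-{6-[(2S,5S,7S)-7-methyl-1,6-dioxaspiro[4.4]nonan-2-yl]hexyl}isobenzofuran-1(3H)-one | COc1cc(OC)c2c(c1)[C@H](CCCCCC[C@H]1CC[C@]3(CC[C@H](C)O3)O1)OC2=O | target

## Step count and least certain steps

Total: 16 steps. Longest linear sequence: 12 steps from non-8-enoic acid 1 (steps 1 to 6, 8 to 11, 15 and 16). The arene branch (steps 12 to 14) and the silyl ether (step 7) are side branches.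

**Step 10 (key step).** The most likely failure is poor facial selectivity in iodine delivery, because the C2'' substituent sits 1,3 to C4'' across an almost flat ring. The anti addition would then give both trans adducts in similar amounts and halve the throughput. A second failure is proton-catalysed closure of ring D without iodine if traces of acid escape the buffer, which scrambles C5''. Fallback: starting from 15, kinetic control is abandoned and ring D is closed with PPTS in CH2Cl2 at rt. This should give 18 together with its C5'' epimer, N-methoxy-N-methyl-7-[(2S,5R,7S)-7-methyl-1,6-dioxaspiro[4.4]nonan-2-yl]heptanamide F1. The two are separated on buffered silica, and F1 is returned to the same acid to re-establish the equilibrium and is funnelled into 18 over several cycles. The route is rejoined at 18, without 17.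

**Step 8 (with the enolization of step 6 that feeds it).** Three processes threaten it: competing enolization of the amide terminus, hydrolysis of the strained five-membered ketene acetal phosphate before oxidative addition, and protonolysis or double-bond migration of the product enol ether during work-up. Fallback: starting from epoxide 5, ring C is made by alkyne cycloisomerization instead of lactone coupling. (S)-tert-Butyl(hex-5-yn-2-yloxy)dimethylsilane F2, obtained by silylation of the commercial alkynol, is lithiated with n-BuLi at −78 °C and complexed with BF3·OEt2, so that the weakly nucleophilic alkynylborate opens 5 at its CH2 carbon without attacking the amide. This gives (8S,14S)-14-[(tert-butyldimethylsilyl)oxy]-8-hydroxy-N-methoxy-N-methylpentadec-10-ynamide F3. A divalent palladium catalyst, PdCl2(MeCN)2, in THF at rt then closes the C8 hydroxyl 5-endo-dig onto the alkyne, and the mixture is quenched with Et3N. The route is rejoined at 14.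

**Step 15.** The chelated, ester-bearing arylmagnesium may add too slowly to the amide at temperatures where it is stable. On warming it may attack its own ester, or the alkoxide of 25 may cyclize onto the neighbouring ester. Fallback: starting from acid 22 and amide 18, the ester is replaced by a carboxylate that cannot act as an electrophile. Treatment of 22 with n-BuLi (2 equiv) in THF at −78 °C gives lithium 2-lithio-4,6-dimethoxybenzoate F4, which is a stronger nucleophile and adds to 18. Neutral work-up gives 2-{7-[(2S,5S,7S)-7-methyl-1,6-dioxaspiro[4.4]nonan-2-yl]heptanoyl}-4,6-dimethoxybenzoic acid F5, in equilibrium with its cyclic lactol. Methylation with MeI and K2CO3 in DMF traps the open form, and the route is rejoined at 26.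

**Step 16.** The ortho ester twists the ketone out of the aryl plane and crowds the arene contact that discriminates the two faces, so hydride transfer may be slow or poorly selective. If free formic acid builds up, C5'' may slowly epimerize, and lactonization may stall at 27. Fallback: starting from 18 and 19, C3 is set on an ester-free ketone and the C1 carbonyl is added last.
- Iodine–magnesium exchange on 19 with i-PrMgCl·LiCl gives (3,5-dimethoxyphenyl)magnesium chloride F6, which acylates on 18 to give 1-(3,5-dimethoxyphenyl)-7-[(2S,5S,7S)-7-methyl-1,6-dioxaspiro[4.4]nonan-2-yl]heptan-1-one F7.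
- The same ruthenium catalyst with HCO2Na in aqueous 2-propanol reduces this unhindered ketone to (1S)-1-(3,5-dimethoxyphenyl)-7-[(2S,5S,7S)-7-methyl-1,6-dioxaspiro[4.4]nonan-2-yl]heptan-1-ol F8.
- NBS with NaHCO3 in MeCN at 0 °C brominates para to a methoxy group and ortho to the carbinol, giving (1S)-1-(2-bromo-3,5-dimethoxyphenyl)-7-[(2S,5S,7S)-7-methyl-1,6-dioxaspiro[4.4]nonan-2-yl]heptan-1-ol F9.
- Carbonylative lactonization with Pd(OAc)2, dppf, CO (1 atm) and Et3N in DMF at 90 °C closes ring B, and the route is rejoined at 28.

## Further compounds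

F1 | step 10 | N-methoxy-N-methyl-7-[(2S,5R,7S)-7-methyl-1,6-dioxaspiro[4.4]nonan-2-yl]heptanamide | CON(C)C(=O)CCCCCC[C@H]1CC[C@@]3(CC[C@H](C)O3)O1
F2 | step 8 | (S)-tert-butyl(hex-5-yn-2-yloxy)dimethylsilane | C#CCC[C@H](C)O[Si](C)(C)C(C)(C)C
F3 | step 8 | (8S,14S)-14-[(tert-butyldimethylsilyl)oxy]-8-hydroxy-N-methoxy-N-methylpentadec-10-ynamide | CON(C)C(=O)CCCCCC[C@H](O)CC#CCC[C@H](C)O[Si](C)(C)C(C)(C)C
F4 | step 15 | lithium 2-lithio-4,6-dimethoxybenzoate | [Li]c1cc(OC)cc(OC)c1C(=O)O[Li]
F5 | step 15 | 2-{7-[(2S,5S,7S)-7-methyl-1,6-dioxaspiro[4.4]nonan-2-yl]heptanoyl}-4,6-dimethoxybenzoic acid | OC(=O)c1c(OC)cc(OC)cc1C(=O)CCCCCC[C@H]2CC[C@]3(CC[C@H](C)O3)O2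
F6 | step 16 | (3,5-dimethoxyphenyl)magnesium chloride | COc1cc([Mg]Cl)cc(OC)c1
F7 | step 16 | 1-(3,5-dimethoxyphenyl)-7-[(2S,5S,7S)-7-methyl-1,6-dioxaspiro[4.4]nonan-2-yl]heptan-1-one | COc1cc(OC)cc(c1)C(=O)CCCCCC[C@H]2CC[C@]3(CC[C@H](C)O3)O2
F8 | step 16 | (1S)-1-(3,5-dimethoxyphenyl)-7-[(2S,5S,7S)-7-methyl-1,6-dioxaspiro[4.4]nonan-2-yl]heptan-1-ol | COc1cc(OC)cc(c1)[C@@H](O)CCCCCC[C@H]2CC[C@]3(CC[C@H](C)O3)O2
F9 | step 16 | (1S)-1-(2-bromo-3,5-dimethoxyphenyl)-7-[(2S,5S,7S)-7-methyl-1,6-dioxaspiro[4.4]nonan-2-yl]heptan-1-ol | COc1cc(OC)c(Br)c(c1)[C@@H](O)CCCCCC[C@H]2CC[C@]3(CC[C@H](C)O3)O2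
A1 | alternative 1 | (2S,8S,15S)-15-[(tert-butyldimethylsilyl)oxy]-15-(3,5-dimethoxyphenyl)-5-(2,2-dimethylhydrazinylidene)pentadecane-2,8-diol | COc1cc(OC)cc(c1)[C@@H](O[Si](C)(C)C(C)(C)C)CCCCCC[C@H](O)CCC(=NN(C)C)CC[C@H](C)O
A2 | alternative 1 | acetone N,N-dimethylhydrazone | CC(C)=NN(C)C
A3 | alternative 1 | (S)-propylene oxide | C[C@H]1CO1
A4 | alternative 1 | tert-butyl{[(1S)-1-(3,5-dimethoxyphenyl)-7-[(2S)-oxiran-2-yl]heptyl]oxy}dimethylsilane | COc1cc(OC)cc(c1)[C@@H](O[Si](C)(C)C(C)(C)C)CCCCCC[C@H]1CO1
A5 | alternative 2 | methyl 2-{(S)-1-[(tert-butyldimethylsilyl)oxy]-7-[(2S,5S,7S)-7-methyl-1,6-dioxaspiro[4.4]nonan-2-yl]heptyl}-4,6-dioxocyclohexane-1-carboxylate | COC(=O)C1C(=O)CC(=O)CC1[C@@H](O[Si](C)(C)C(C)(C)C)CCCCCC[C@H]1CC[C@]3(CC[C@H](C)O3)O1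
A6 | alternative 2 | dimethyl malonate | COC(=O)CC(=O)OC
A7 | alternative 2 | (3E,5S)-5-[(tert-butyldimethylsilyl)oxy]-11-[(2S,5S,7S)-7-methyl-1,6-dioxaspiro[4.4]nonan-2-yl]undec-3-en-2-one | CC(=O)/C=C/[C@@H](O[Si](C)(C)C(C)(C)C)CCCCCC[C@H]1CC[C@]3(CC[C@H](C)O3)O1
A8 | alternative 3 | (Z)-5,7-dimethoxy-3-{6-[(2S,5S,7S)-7-methyl-1,6-dioxaspiro[4.4]nonan-2-yl]hexylidene}isobenzofuran-1(3H)-one | COc1cc(OC)c2c(c1)/C(=C/CCCCC[C@H]1CC[C@]3(CC[C@H](C)O3)O1)OC2=O
A9 | alternative 3 | (2S,5S,7S)-2-(hept-6-yn-1-yl)-7-methyl-1,6-dioxaspiro[4.4]nonane | C#CCCCCC[C@H]1CC[C@]3(CC[C@H](C)O3)O1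
A10 | alternative 3 | 2-iodo-4,6-dimethoxybenzoic acid | OC(=O)c1c(I)cc(OC)cc1OC
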